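**Retrosynthetic overview**

1. Feature: the fully substituted carbinol carbon (C2 of the 2-arylpropane-1,2,3-triol core) is bonded to the benzene carbon that is ortho to the phenolic O–H and para to the ring carbon carrying CH2O-acyl. A metal phenoxide builds exactly this O–C(ar)–C(ar)–C(OH) array when it hands a chelated α-keto ester to its ortho carbon.
2. Fragments: phenol 3 from 3-hydroxybenzyl alcohol 1 and (R)-2-methylbutanoic acid 2 (Mitsunobu); acyloxypyruvate 6 from ethyl bromopyruvate 4 and the cesium salt 5 of 2.
3. Key disconnection: the aryl–C(OH) bond of hydroxy ester 7, made from 3 and 6 by an enantioselective ortho Friedel–Crafts hydroxyalkylation. The two carbinol arms are already different there (CO2Et against CH2O-acyl).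
4. Endgame: phenol silylation (8), hydroxyl-directed reduction of the ethyl ester (9), angeloylation with angelic acid 10 through mixed anhydride 11 (12), desilylation (13).
5. Rings: none is formed; the benzene ring is bought with 1.

Key step: step 3

Assumption: the sense of induction of the Ti(OiPr)4/BINOL catalyst with this keto ester cannot be predicted with confidence. A single BINOL enantiomer is meant in step 3, and a first run shows which is the one leading to the (R)-carbinol.

**Route**

Step 1
Reactants: 1 3-hydroxybenzyl alcohol; 2 (2R)-2-methylbutanoic acid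
Product: 3 3-hydroxybenzyl (2R)-2-methylbutanoate
Conditions: PPh3, DIAD, THF, 0 °C → rt
Reagents that add atoms: none
Why: Mitsunobu esterification turns only the benzylic hydroxyl into an alkoxyphosphonium leaving group and the carboxylate, far more acidic than the phenol, displaces it, so the phenol should stay free and the α-stereocentre of the acid, never activated as an acyl donor, should stay (R).

Step 2
Reactants: 4 ethyl bromopyruvate; 2 (2R)-2-methylbutanoic acid
Product: 6 ethyl 3-{[(2R)-2-methylbutanoyl]oxy}-2-oxopropanoate, via cesium (2R)-2-methylbutanoate 5 (not isolated)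
Conditions: 2, Cs2CO3 (0.5 equiv), MeOH, rt, evaporate; then 4, DMF, 4 Å MS, 0 °C → rt
Reagents that add atoms: none
Why: SN2 displacement of an α-bromoketone bromide by a carboxylate (phenacyl-ester type alkylation), in which the weakly basic cesium carboxylate should substitute at the activated CH2Br faster than it enolises the pyruvate, and the stereocentre of the acid is not involved.

Step 3
Reactants: 3 3-hydroxybenzyl (2R)-2-methylbutanoate; 6 ethyl 3-{[(2R)-2-methylbutanoyl]oxy}-2-oxopropanoate
Product: 7 ethyl (2R)-2-hydroxy-2-[2-hydroxy-4-({[(2R)-2-methylbutanoyl]oxy}methyl)phenyl]-3-{[(2R)-2-methylbutanoyl]oxy}propanoate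
Conditions: Ti(OiPr)4 (10 mol %), BINOL (20 mol %, the enantiomer leading to the (R)-carbinol), 4 Å MS, toluene, 0 °C → rt
Reagents that add atoms: none
Why: Proposed new method: the phenol of 3 should exchange for isopropoxide on the BINOL-bound tetravalent titanium centre, the ketone and ester carbonyls of 6 should chelate the same metal, and ring carbon C6 of the bound phenoxide then attacks the ketone carbon through a six-membered cyclic transition state, after which tautomerisation restores the aromatic ring and proton transfer releases 7 and the catalyst. The closest known reaction type is the Ti(OiPr)4/BINOL-catalysed enantioselective ortho Friedel–Crafts hydroxyalkylation of phenols with glyoxylates and trifluoropyruvate, together with the ortho-specific hydroxyalkylation of stoichiometric magnesium and aluminium phenoxides with pyruvates, whereas a catalytic asymmetric version with an enolisable, non-fluorinated 3-acyloxypyruvate has not been shown. No ring is closed; one C–C bond (aryl C6 to the carbinol carbon) and one stereocentre are formed. The carbinol configuration is set by the BINOL ligand, which shields one face of the chelated ketone so that the arene adds to the Si face (priorities O > CO2Et > CH2O-acyl) and gives the (R)-carbinol. The step needs ortho over para regioselectivity, which delivery from the titanium-bound phenoxide oxygen secures, and C6 over C2 selectivity, which follows from C2 being flanked by the oxygen and the CH2O-acyl group. The ketone is the only carbonyl of 6 electrophilic enough to react, so both (R)-2-methylbutanoates are bystanders.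

Step 4
Reactants: 7 ethyl (2R)-2-hydroxy-2-[2-hydroxy-4-({[(2R)-2-methylbutanoyl]oxy}methyl)phenyl]-3-{[(2R)-2-methylbutanoyl]oxy}propanoate
Product: 8 ethyl (2R)-2-{2-[(tert-butyldimethylsilyl)oxy]-4-({[(2R)-2-methylbutanoyl]oxy}methyl)phenyl}-2-hydroxy-3-{[(2R)-2-methylbutanoyl]oxy}propanoate
Conditions: TBSCl, imidazole, DMF, rt
Reagents that add atoms: TBSCl, CC(C)(C)[Si](C)(C)Cl
Why: Silyl ether formation with TBSCl and imidazole takes the phenolic hydroxyl while the tertiary alcohol is inert to this reagent, and the mild base at room temperature should neither lactonise the hydroxy ester nor move an acyl group.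

Step 5
Reactants: 8 ethyl (2R)-2-{2-[(tert-butyldimethylsilyl)oxy]-4-({[(2R)-2-methylbutanoyl]oxy}methyl)phenyl}-2-hydroxy-3-{[(2R)-2-methylbutanoyl]oxy}propanoate
Product: 9 (2S)-2-{2-[(tert-butyldimethylsilyl)oxy]-4-({[(2R)-2-methylbutanoyl]oxy}methyl)phenyl}-2,3-dihydroxypropyl (2R)-2-methylbutanoate
Conditions: BH3·SMe2 (1.5 equiv), NaBH4 (5 mol %), THF, 0 °C → rt; MeOH quench
Reagents that add atoms: none
Why: Hydroxyl-directed borane reduction of an α-hydroxy ester, in which the tertiary hydroxyl forms an alkoxyborane that delivers hydride through a five-membered chelate to the adjacent ethyl ester only, so the two α-branched 2-methylbutanoates should survive, the non-basic medium disfavours 1,3-acyl migration, and the carbinol centre is untouched (its descriptor becomes S only through the change in CIP priorities).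

Step 6
Reactants: 9 (2S)-2-{2-[(tert-butyldimethylsilyl)oxy]-4-({[(2R)-2-methylbutanoyl]oxy}methyl)phenyl}-2,3-dihydroxypropyl (2R)-2-methylbutanoate; 10 angelic acid
Product: 12 (2R)-2-{2-[(tert-butyldimethylsilyl)oxy]-4-({[(2R)-2-methylbutanoyl]oxy}methyl)phenyl}-2-hydroxy-3-{[(2R)-2-methylbutanoyl]oxy}propyl (2Z)-2-methylbut-2-enoate, via angelic 2,4,6-trichlorobenzoic anhydride 11 (not isolated)
Conditions: 10, 2,4,6-Cl3C6H2COCl, Et3N, toluene, rt; then 9, 75 °C (no DMAP)
Reagents that add atoms: none
Why: Yamaguchi-type mixed-anhydride esterification run without a nucleophilic catalyst, in which the primary hydroxyl attacks the unhindered angeloyl carbonyl of 11, the tertiary hydroxyl is too hindered to react, and leaving out DMAP avoids the conjugate addition–elimination that would isomerise the (Z)-alkene to the tiglate.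

Step 7
Reactants: 12 (2R)-2-{2-[(tert-butyldimethylsilyl)oxy]-4-({[(2R)-2-methylbutanoyl]oxy}methyl)phenyl}-2-hydroxy-3-{[(2R)-2-methylbutanoyl]oxy}propyl (2Z)-2-methylbut-2-enoate
Product: 13 (2R)-2-hydroxy-2-[2-hydroxy-4-({[(2R)-2-methylbutanoyl]oxy}methyl)phenyl]-3-{[(2R)-2-methylbutanoyl]oxy}propyl (2Z)-2-methylbut-2-enoate
Conditions: Bu4NF, AcOH (1:1), THF, 0 °C
Reagents that add atoms: none
Why: Fluoride cleavage of an aryl silyl ether, which is much more labile than an alkyl one, under acetic acid buffering that keeps the medium near neutral so that the three esters, the (Z)-alkene and all stereocentres should be unchanged.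

**Compound list**

1 | 3-hydroxybenzyl alcohol | OCc1cccc(O)c1 | starting material
2 | (2R)-2-methylbutanoic acid | CC[C@@H](C)C(=O)O | starting material
3 | 3-hydroxybenzyl (2R)-2-methylbutanoate | Oc1cccc(COC(=O)[C@H](C)CC)c1 | intermediate
4 | ethyl bromopyruvate | CCOC(=O)C(=O)CBr | starting material
5 | cesium (2R)-2-methylbutanoate | CC[C@@H](C)C(=O)[O-].[Cs+] | intermediate
6 | ethyl 3-{[(2R)-2-methylbutanoyl]oxy}-2-oxopropanoate | CCOC(=O)C(=O)COC(=O)[C@H](C)CC | intermediate
7 | ethyl (2R)-2-hydroxy-2-[2-hydroxy-4-({[(2R)-2-methylbutanoyl]oxy}methyl)phenyl]-3-{[(2R)-2-methylbutanoyl]oxy}propanoate | CCOC(=O)[C@](O)(COC(=O)[C@H](C)CC)c1ccc(COC(=O)[C@H](C)CC)cc1O | intermediate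
8 | ethyl (2R)-2-{2-[(tert-butyldimethylsilyl)oxy]-4-({[(2R)-2-methylbutanoyl]oxy}methyl)phenyl}-2-hydroxy-3-{[(2R)-2-methylbutanoyl]oxy}propanoate | CCOC(=O)[C@](O)(COC(=O)[C@H](C)CC)c1ccc(COC(=O)[C@H](C)CC)cc1O[Si](C)(C)C(C)(C)C | intermediate
9 | (2S)-2-{2-[(tert-butyldimethylsilyl)oxy]-4-({[(2R)-2-methylbutanoyl]oxy}methyl)phenyl}-2,3-dihydroxypropyl (2R)-2-methylbutanoate | OC[C@](O)(COC(=O)[C@H](C)CC)c1ccc(COC(=O)[C@H](C)CC)cc1O[Si](C)(C)C(C)(C)C | intermediate
10 | angelic acid, (2Z)-2-methylbut-2-enoic acid | C/C=C(/C)C(=O)O | starting material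
11 | angelic 2,4,6-trichlorobenzoic anhydride | C/C=C(/C)C(=O)OC(=O)c1c(Cl)cc(Cl)cc1Cl | intermediate
12 | (2R)-2-{2-[(tert-butyldimethylsilyl)oxy]-4-({[(2R)-2-methylbutanoyl]oxy}methyl)phenyl}-2-hydroxy-3-{[(2R)-2-methylbutanoyl]oxy}propyl (2Z)-2-methylbut-2-enoate | C/C=C(/C)C(=O)OC[C@](O)(COC(=O)[C@H](C)CC)c1ccc(COC(=O)[C@H](C)CC)cc1O[Si](C)(C)C(C)(C)C | intermediate
13 | (2R)-2-hydroxy-2-[2-hydroxy-4-({[(2R)-2-methylbutanoyl]oxy}methyl)phenyl]-3-{[(2R)-2-methylbutanoyl]oxy}propyl (2Z)-2-methylbut-2-enoate | C/C=C(/C)C(=O)OC[C@](O)(COC(=O)[C@H](C)CC)c1ccc(COC(=O)[C@H](C)CC)cc1O | target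

**Step count**

Total steps: 7. Longest linear sequence: 6 steps (step 1 or step 2, then steps 3 to 7).

**Steps most likely to fail**

Step 3 (Proposed new method). The ketone of 6 is less electrophilic than the glyoxylates and trifluoropyruvate of the known cases, so turnover may be slow. The product, a chelating phenol–carbinol–ester, may hold on to the titanium. An unchelated background reaction may attack the para position, the keto ester may enolise and self-condense, and facial selectivity may be poor.
Fallback, from 3 and 6 back to 7: phenol 3 is deprotonated with EtMgBr (1.0 equiv, Et2O–toluene, 0 °C) to give bromomagnesium 3-({[(2R)-2-methylbutanoyl]oxy}methyl)phenoxide F1. This is treated with 6 in toluene at room temperature. The ortho-specific hydroxyalkylation of magnesium phenoxides by α-oxo esters is known chemistry and should form the same aryl–C(OH) bond without facial control. It would give 7 together with its carbinol epimer, ethyl (2S)-2-hydroxy-2-[2-hydroxy-4-({[(2R)-2-methylbutanoyl]oxy}methyl)phenyl]-3-{[(2R)-2-methylbutanoyl]oxy}propanoate F2. The two diastereomers are separated by preparative HPLC and 7 goes on to step 4.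

Step 5. Hydride delivery from the hindered tertiary alkoxyborane may be slow, and prolonged exposure to borane may then start to reduce the 2-methylbutanoates. A 1,3-acyl shift in the freed diol would erode the carbinol configuration.
Fallback, from 7 back to 9: 7 is lactonised (p-TsOH cat., toluene, 80 °C, loss of ethanol) to [(3R)-3-hydroxy-3-({[(2R)-2-methylbutanoyl]oxy}methyl)-2-oxo-2,3-dihydro-1-benzofuran-6-yl]methyl (2R)-2-methylbutanoate F3. Its aryl lactone is far more electrophilic than the alkyl esters and is reduced with NaBH4 (THF–EtOH, −20 °C, AcOH quench) to (2S)-2,3-dihydroxy-2-[2-hydroxy-4-({[(2R)-2-methylbutanoyl]oxy}methyl)phenyl]propyl (2R)-2-methylbutanoate F4. Phenol and primary alcohol are both silylated (TBSCl, imidazole, DMF) to (2R)-3-[(tert-butyldimethylsilyl)oxy]-2-{2-[(tert-butyldimethylsilyl)oxy]-4-({[(2R)-2-methylbutanoyl]oxy}methyl)phenyl}-2-hydroxypropyl (2R)-2-methylbutanoate F5. The alkyl silyl ether alone is then cleaved with PPTS in MeOH at room temperature, the aryl silyl ether being stable to mild acid, which gives 9.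

Step 6. Activation of angelic acid may isomerise the (Z)-alkene to the tiglate. Acylation of the neopentyl-type primary alcohol may be slow enough at 75 °C for the neighbouring 2-methylbutanoyl group to shift onto the free primary hydroxyl, which after acylation would appear as the carbinol epimer.
Fallback, from 9 back to 12: the primary hydroxyl of 9 is esterified under Steglich conditions (EDC·HCl, DMAP cat., CH2Cl2, 0 °C) with 2-[bis(2,2,2-trifluoroethoxy)phosphoryl]propanoic acid, obtained by saponifying its commercial ethyl ester. This gives (2R)-2-{2-[(tert-butyldimethylsilyl)oxy]-4-({[(2R)-2-methylbutanoyl]oxy}methyl)phenyl}-2-hydroxy-3-{[(2R)-2-methylbutanoyl]oxy}propyl 2-[bis(2,2,2-trifluoroethoxy)phosphoryl]propanoate F6 as both epimers at the phosphorus-bearing carbon. A Still–Gennari olefination with acetaldehyde (KN(SiMe3)2, 18-crown-6, THF, −78 °C) then builds the (Z)-2-methylbut-2-enoate in place, so no activated angelic acid is needed, and gives 12.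

**Further compounds**

F1 | step 3 | bromomagnesium 3-({[(2R)-2-methylbutanoyl]oxy}methyl)phenoxide | CC[C@@H](C)C(=O)OCc1cccc(O[Mg]Br)c1
F2 | step 3 | ethyl (2S)-2-hydroxy-2-[2-hydroxy-4-({[(2R)-2-methylbutanoyl]oxy}methyl)phenyl]-3-{[(2R)-2-methylbutanoyl]oxy}propanoate | CCOC(=O)[C@@](O)(COC(=O)[C@H](C)CC)c1ccc(COC(=O)[C@H](C)CC)cc1O
F3 | step 5 | [(3R)-3-hydroxy-3-({[(2R)-2-methylbutanoyl]oxy}methyl)-2-oxo-2,3-dihydro-1-benzofuran-6-yl]methyl (2R)-2-methylbutanoate | O=C1Oc2cc(COC(=O)[C@H](C)CC)ccc2[C@@]1(O)COC(=O)[C@H](C)CC
F4 | step 5 | (2S)-2,3-dihydroxy-2-[2-hydroxy-4-({[(2R)-2-methylbutanoyl]oxy}methyl)phenyl]propyl (2R)-2-methylbutanoate | OC[C@](O)(COC(=O)[C@H](C)CC)c1ccc(COC(=O)[C@H](C)CC)cc1O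
F5 | step 5 | (2R)-3-[(tert-butyldimethylsilyl)oxy]-2-{2-[(tert-butyldimethylsilyl)oxy]-4-({[(2R)-2-methylbutanoyl]oxy}methyl)phenyl}-2-hydroxypropyl (2R)-2-methylbutanoate | CC(C)(C)[Si](C)(C)OC[C@](O)(COC(=O)[C@H](C)CC)c1ccc(COC(=O)[C@H](C)CC)cc1O[Si](C)(C)C(C)(C)C
F6 | step 6 | (2R)-2-{2-[(tert-butyldimethylsilyl)oxy]-4-({[(2R)-2-methylbutanoyl]oxy}methyl)phenyl}-2-hydroxy-3-{[(2R)-2-methylbutanoyl]oxy}propyl 2-[bis(2,2,2-trifluoroethoxy)phosphoryl]propanoate | CC(C(=O)OC[C@](O)(COC(=O)[C@H](C)CC)c1ccc(COC(=O)[C@H](C)CC)cc1O[Si](C)(C)C(C)(C)C)P(=O)(OCC(F)(F)F)OCC(F)(F)F
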